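**Retrosynthetic overview**

1. The cycloheptene is the last ring. It is closed on the finished cyclopentane by a one-pot (5+2) annulation that brings in C9–C10 as vinyltriphenylphosphonium bromide: C1–C10 by conjugate addition of the C1 enolate, C8=C9 by intramolecular Wittig reaction of the resulting ylide with the C8 methyl ketone.
2. Enabling feature: the quaternary ring-fusion carbon C1 is alpha to the C2 ketone of the five-membered ring, and the C6 oxygen of the seven-membered ring sits on the neighbouring side chain. The C1 enolate is therefore stored as the enol 4-methoxybenzoate of C2; the C6 alkoxide takes that acyl group, which frees the enolate regiospecifically and leaves the ester of the target on C6.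
3. Side chain C6–C7–C8(CH3): nitrile oxide cycloaddition (from nitroethane) to a C5 vinyl group, then N–O cleavage. The C5 vinyl group comes from alkoxide-directed conjugate addition of vinylmagnesium bromide to (R)-4-hydroxy-4-isopropyl-2-methylcyclopent-2-enone, with trapping of the C1=C2 enolate.
4. Cyclopentenone (first ring): alkyne hydration and intramolecular aldol condensation, after alkylation of the dioxolanone of (R)-2-hydroxy-3-methylbutanoic acid (chiral-pool source of C4 with its OH and isopropyl group) with 1-bromobut-2-yne.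
5. Ring order: five-membered ring in step 4, seven-membered ring in step 9. C4 comes from the pool; C5, C6 and C1 are set by substrate control.

Key step: step 9

Remark (numbering used in the text, daucane skeleton of the target): C1 = ring-fusion carbon with CH3; C2 = ring ketone; C3 = CH2; C4 = C(OH)(isopropyl); C5 = ring-fusion CH; C6 = CH–O-ester; C7 = CH2; C8 = C(CH3)=; C9 = =CH; C10 = CH2. Compounds 1, 2, 4, 10, 13, 16 and 21 are taken as commercial.

**Step 1**
Reactants: 1 (R)-2-hydroxy-3-methylbutanoic acid; 2 pivalaldehyde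
Product: 3 (2R,5R)-2-tert-butyl-5-(propan-2-yl)-1,3-dioxolan-4-one
Conditions: TsOH·H2O (cat.), H2SO4 (cat.), pentane, reflux, Dean–Stark
Reagents that add atoms: none
Why: Acid-catalysed acetalization with water removal (self-regeneration of stereocenters) should give the thermodynamically preferred cis-2,5-disubstituted dioxolanone, so the acetal carbon records the configuration of the carbinol carbon.

**Step 2**
Reactants: 3 (2R,5R)-2-tert-butyl-5-(propan-2-yl)-1,3-dioxolan-4-one; 4 1-bromobut-2-yne
Product: 5 (2R,5R)-5-(but-2-yn-1-yl)-2-tert-butyl-5-(propan-2-yl)-1,3-dioxolan-4-one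
Conditions: LDA, THF, −78 °C; then 4, −78 → −30 °C
Reagents that add atoms: none
Why: Enolate alkylation of the dioxolanone: the propargylic bromide should enter anti to the tert-butyl group, which puts the butynyl group where the hydrogen was (overall retention) and creates the fully substituted carbinol carbon that becomes C4.

**Step 3**
Reactants: 5 (2R,5R)-5-(but-2-yn-1-yl)-2-tert-butyl-5-(propan-2-yl)-1,3-dioxolan-4-one
Product: 6 (2R,5R)-5-(but-2-yn-1-yl)-2-tert-butyl-5-(propan-2-yl)-1,3-dioxolan-4-ol (lactol, both C4 epimers)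
Conditions: DIBAL-H (1.1 equiv), CH2Cl2, −78 °C; Rochelle salt work-up
Reagents that add atoms: none
Why: DIBAL-H half-reduction of the lactone-type carbonyl should stop at the aluminium hemiacetal at −78 °C and give the lactol; the internal alkyne and the acetal are inert.

**Step 4**
Reactants: 6 (2R,5R)-5-(but-2-yn-1-yl)-2-tert-butyl-5-(propan-2-yl)-1,3-dioxolan-4-ol
Product: 9 (4R)-4-hydroxy-2-methyl-4-(propan-2-yl)cyclopent-2-en-1-one, via keto lactol 7 (not isolated), via open-chain hydroxy keto aldehyde 8 (not isolated)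
Conditions: (i) Ph3PAuNTf2 (2 mol%), dioxane/H2O, 60 °C; (ii) pyrrolidine, AcOH, 60 °C
Reagents that add atoms: water, O
Why: Gold(I)-catalysed alkyne hydration, steered by 5-exo-dig participation of the lactol hydroxyl, should put the ketone on the alkyne carbon nearer to C4; after loss of pivalaldehyde the 4-oxo-aldehyde should undergo amine-catalysed intramolecular aldol condensation, and since the aldehyde has no alpha-hydrogen only the ethyl-ketone CH2 can close the five-membered enone, with C4 untouched.

**Step 5**
Reactants: 9 (4R)-4-hydroxy-2-methyl-4-(propan-2-yl)cyclopent-2-en-1-one; 10 vinylmagnesium bromide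
Product: 12 (3R,4R)-3-ethenyl-2-methyl-4-(propan-2-yl)-1,4-bis(triethylsilyloxy)cyclopent-1-ene, via magnesium enolate 11 (not isolated)
Conditions: 10 (3.2 equiv), THF, −40 → 0 °C; then TESOTf, 2,6-lutidine, −78 → 0 °C
Reagents that add atoms: triethylsilyl trifluoromethanesulfonate, CC[Si](CC)(CC)OS(=O)(=O)C(F)(F)F
Why: Alkoxide-directed (ligand-assisted) conjugate addition of a Grignard reagent to a gamma-oxido enone: the bromomagnesium alkoxide should deliver the vinyl group to C5 on its own face, which is also the face opposite to the isopropyl group, and silylation traps the enolate regiospecifically at C1=C2 and protects the tertiary oxygen.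

**Step 6**
Reactants: 12 (3R,4R)-3-ethenyl-2-methyl-4-(propan-2-yl)-1,4-bis(triethylsilyloxy)cyclopent-1-ene; 13 4-methoxybenzoic anhydride
Product: 15 (3R,4R)-3-ethenyl-2-methyl-4-(propan-2-yl)-4-(triethylsilyloxy)cyclopent-1-en-1-yl 4-methoxybenzoate, via lithium enolate 14 (not isolated)
Conditions: MeLi (1.05 equiv), THF, 0 °C → rt; then 13, −78 °C
Reagents that add atoms: none
Why: Methyllithium cleavage of the silyl enol ether should give the lithium enolate regiospecifically, and O-acylation with the anhydride should give the enol ester without enolate equilibration; the tertiary silyl ether and the vinyl group are inert.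

**Step 7**
Reactants: 15 (3R,4R)-3-ethenyl-2-methyl-4-(propan-2-yl)-4-(triethylsilyloxy)cyclopent-1-en-1-yl 4-methoxybenzoate; 16 nitroethane
Product: 18 (3S,4R)-2-methyl-3-[(5S)-3-methyl-4,5-dihydro-1,2-oxazol-5-yl]-4-(propan-2-yl)-4-(triethylsilyloxy)cyclopent-1-en-1-yl 4-methoxybenzoate, via acetonitrile oxide 17 (not isolated)
Conditions: PhNCO (2.2 equiv), Et3N (cat.), toluene, rt → 50 °C
Reagents that add atoms: none
Why: Mukaiyama–Hoshino dehydration of nitroethane gives acetonitrile oxide, whose 1,3-dipolar cycloaddition to the monosubstituted alkene is regioselective for the 5-substituted isoxazoline; C6 should follow the inside/outside/anti transition-state model (quaternary C4 anti to the incoming dipole, C1 inside, hydrogen outside), and the hindered tetrasubstituted enol ester alkene should not compete.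

**Step 8**
Reactants: 18 (3S,4R)-2-methyl-3-[(5S)-3-methyl-4,5-dihydro-1,2-oxazol-5-yl]-4-(propan-2-yl)-4-(triethylsilyloxy)cyclopent-1-en-1-yl 4-methoxybenzoate
Product: 20 (3S,4R)-3-[(1S)-1-hydroxy-3-oxobutyl]-2-methyl-4-(propan-2-yl)-4-(triethylsilyloxy)cyclopent-1-en-1-yl 4-methoxybenzoate, via hydroxy imine 19 (not isolated)
Conditions: Raney Ni, H2 (1 atm), B(OH)3, MeOH/H2O (5:1), rt
Reagents that add atoms: water, O
Why: Hydrogenolysis of the N–O bond and hydrolysis of the beta-hydroxy imine should unmask the beta-hydroxy methyl ketone with C6 unchanged; the weakly acidic buffer avoids retro-aldol cleavage, and the enol ester and silyl ether should not be affected.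

**Step 9**
Reactants: 20 (3S,4R)-3-[(1S)-1-hydroxy-3-oxobutyl]-2-methyl-4-(propan-2-yl)-4-(triethylsilyloxy)cyclopent-1-en-1-yl 4-methoxybenzoate; 21 vinyltriphenylphosphonium bromide
Product: 25 (3R,3aS,4S,8aR)-6,8a-dimethyl-1-oxo-3-(propan-2-yl)-3-(triethylsilyloxy)-1,2,3,3a,4,5,8,8a-octahydroazulen-4-yl 4-methoxybenzoate, via lithium alkoxide 22 (not isolated), via lithium enolate 23 (not isolated), via phosphorus ylide 24 (not isolated)
Conditions: LiHMDS (1.05 equiv), THF, −78 → −10 °C; then 21 (1.5 equiv), DMPU, −10 → 45 °C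
Reagents that add atoms: none
Why: Proposed new method: LiHMDS deprotonates the C6 hydroxyl and the alkoxide 22 takes the 4-methoxybenzoyl group from the enol ester oxygen (O-to-O acyl transfer through a seven-membered transition state, the enolate being the better leaving group), which puts the ester of the target on C6 and releases the tetrasubstituted C1=C2 lithium enolate 23 regiospecifically; 23 adds through C1 to the CH2 end of the vinylphosphonium salt (C1–C10 bond) and the ylide 24 formed at C9 olefinates the C8 methyl ketone in the same molecule (C8=C9 bond). The closest known chemistry is the Schweizer annulation (conjugate addition of an enolate to vinyltriphenylphosphonium bromide, then intramolecular Wittig reaction), established for five- and six-membered carbocycles, together with the release of ketone enolates from enol esters by nucleophilic cleavage; what is new is the internal alkoxide as the trigger and the closure of a seven-membered ring. The cycloheptene closes by intramolecular Wittig olefination (7-exo-trig attack of the ylide carbon on the ketone, then collapse of the oxaphosphetane), which can only place the new trisubstituted alkene cis inside the ring. The quaternary stereocenter C1 is set in the conjugate addition, the phosphonium salt approaching the enolate face opposite to the bulky C5 side chain, so that C10 ends up trans to C6 (trans ring fusion) and the methyl group cis to the C4 oxygen. The step needs C-alkylation at C1 to outrun proton transfer from C7 (which would end in loss of 4-methoxybenzoate) and has to cope with reversible aldol addition of C1 to the C8 ketone; this should be secured by the cold, regiospecific release of the enolate, by the unhindered cationic acceptor used in excess, and by the ready reversal of a ketone–ketone aldol addition that joins two fully substituted carbons. The phosphonium salt and the polar cosolvent are added only after the acyl transfer, so that the free alkoxide can neither add to the salt nor pass the triethylsilyl group from the C4 oxygen to C6.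

**Step 10**
Reactants: 25 (3R,3aS,4S,8aR)-6,8a-dimethyl-1-oxo-3-(propan-2-yl)-3-(triethylsilyloxy)-1,2,3,3a,4,5,8,8a-octahydroazulen-4-yl 4-methoxybenzoate
Product: 26 (3R,3aS,4S,8aR)-3-hydroxy-6,8a-dimethyl-1-oxo-3-(propan-2-yl)-1,2,3,3a,4,5,8,8a-octahydroazulen-4-yl 4-methoxybenzoate (CNP0232277.1)
Conditions: HF·pyridine, pyridine, THF, 0 °C → rt
Reagents that add atoms: none
Why: Fluoride-mediated desilylation under buffered, base-free conditions should free the tertiary alcohol without retro-aldol opening or dehydration of the beta-hydroxy ketone and without ester migration.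

**Compound list**

1 | (R)-2-hydroxy-3-methylbutanoic acid | CC(C)[C@@H](O)C(=O)O | starting material
2 | pivalaldehyde | CC(C)(C)C=O | starting material
3 | (2R,5R)-2-tert-butyl-5-(propan-2-yl)-1,3-dioxolan-4-one | CC(C)[C@H]1O[C@@H](C(C)(C)C)OC1=O | intermediate
4 | 1-bromobut-2-yne | CC#CCBr | starting material
5 | (2R,5R)-5-(but-2-yn-1-yl)-2-tert-butyl-5-(propan-2-yl)-1,3-dioxolan-4-one | CC(C)[C@@]1(CC#CC)O[C@@H](C(C)(C)C)OC1=O | intermediate
6 | (2R,5R)-5-(but-2-yn-1-yl)-2-tert-butyl-5-(propan-2-yl)-1,3-dioxolan-4-ol | CC(C)[C@@]1(CC#CC)O[C@@H](C(C)(C)C)OC1O | intermediate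
7 | keto lactol, 1-[(2R,4R)-2-tert-butyl-5-hydroxy-4-(propan-2-yl)-1,3-dioxolan-4-yl]butan-2-one | CC(C)[C@@]1(CC(=O)CC)O[C@@H](C(C)(C)C)OC1O | intermediate (not isolated)
8 | (2R)-2-hydroxy-4-oxo-2-(propan-2-yl)hexanal | CCC(=O)C[C@@](O)(C(C)C)C=O | intermediate (not isolated)
9 | (4R)-4-hydroxy-2-methyl-4-(propan-2-yl)cyclopent-2-en-1-one | O=C1C[C@@](O)(C(C)C)C=C1C | intermediate
10 | vinylmagnesium bromide | C=C[Mg]Br | starting material
11 | bis(bromomagnesium) enolate–alkoxide of the conjugate adduct (vinyl cis to the C4 oxygen) | CC1=C(O[Mg]Br)C[C@@](O[Mg]Br)(C(C)C)[C@@H]1C=C | intermediate (not isolated)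
12 | (3R,4R)-3-ethenyl-2-methyl-4-(propan-2-yl)-1,4-bis(triethylsilyloxy)cyclopent-1-ene | CC1=C(O[Si](CC)(CC)CC)C[C@@](O[Si](CC)(CC)CC)(C(C)C)[C@@H]1C=C | intermediate
13 | 4-methoxybenzoic anhydride | COc1ccc(cc1)C(=O)OC(=O)c1ccc(OC)cc1 | starting material
14 | lithium (3R,4R)-3-ethenyl-2-methyl-4-(propan-2-yl)-4-(triethylsilyloxy)cyclopent-1-en-1-olate | [Li+].CC1=C([O-])C[C@@](O[Si](CC)(CC)CC)(C(C)C)[C@@H]1C=C | intermediate (not isolated)
15 | (3R,4R)-3-ethenyl-2-methyl-4-(propan-2-yl)-4-(triethylsilyloxy)cyclopent-1-en-1-yl 4-methoxybenzoate | CC1=C(OC(=O)c2ccc(OC)cc2)C[C@@](O[Si](CC)(CC)CC)(C(C)C)[C@@H]1C=C | intermediate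
16 | nitroethane | CC[N+](=O)[O-] | starting material
17 | acetonitrile oxide | CC#[N+][O-] | intermediate (not isolated)
18 | (3S,4R)-2-methyl-3-[(5S)-3-methyl-4,5-dihydro-1,2-oxazol-5-yl]-4-(propan-2-yl)-4-(triethylsilyloxy)cyclopent-1-en-1-yl 4-methoxybenzoate | CC1=C(OC(=O)c2ccc(OC)cc2)C[C@@](O[Si](CC)(CC)CC)(C(C)C)[C@@H]1[C@@H]1CC(C)=NO1 | intermediate
19 | (3S,4R)-3-[(1S)-1-hydroxy-3-iminobutyl]-2-methyl-4-(propan-2-yl)-4-(triethylsilyloxy)cyclopent-1-en-1-yl 4-methoxybenzoate | CC1=C(OC(=O)c2ccc(OC)cc2)C[C@@](O[Si](CC)(CC)CC)(C(C)C)[C@@H]1[C@@H](O)CC(C)=N | intermediate (not isolated)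
20 | (3S,4R)-3-[(1S)-1-hydroxy-3-oxobutyl]-2-methyl-4-(propan-2-yl)-4-(triethylsilyloxy)cyclopent-1-en-1-yl 4-methoxybenzoate | CC1=C(OC(=O)c2ccc(OC)cc2)C[C@@](O[Si](CC)(CC)CC)(C(C)C)[C@@H]1[C@@H](O)CC(C)=O | intermediate
21 | vinyltriphenylphosphonium bromide | C=C[P+](c1ccccc1)(c1ccccc1)c1ccccc1.[Br-] | starting material
22 | lithium C6 alkoxide of 20 | CC1=C(OC(=O)c2ccc(OC)cc2)C[C@@](O[Si](CC)(CC)CC)(C(C)C)[C@@H]1[C@@H]([O-])CC(C)=O.[Li+] | intermediate (not isolated)
23 | lithium C1=C2 enolate carrying the C6 4-methoxybenzoate | CC1=C([O-])C[C@@](O[Si](CC)(CC)CC)(C(C)C)[C@@H]1[C@H](CC(C)=O)OC(=O)c1ccc(OC)cc1.[Li+] | intermediate (not isolated)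
24 | triphenylphosphonium ylide of the C1 conjugate adduct (C10 trans to the C5 side chain) | C[C@]1(CC=P(c2ccccc2)(c2ccccc2)c2ccccc2)C(=O)C[C@@](O[Si](CC)(CC)CC)(C(C)C)[C@@H]1[C@H](CC(C)=O)OC(=O)c1ccc(OC)cc1 | intermediate (not isolated)
25 | (3R,3aS,4S,8aR)-6,8a-dimethyl-1-oxo-3-(propan-2-yl)-3-(triethylsilyloxy)-1,2,3,3a,4,5,8,8a-octahydroazulen-4-yl 4-methoxybenzoate | COc1ccc(C(=O)O[C@H]2CC(C)=CC[C@@]3(C)C(=O)C[C@@](O[Si](CC)(CC)CC)(C(C)C)[C@H]23)cc1 | intermediate
26 | (3R,3aS,4S,8aR)-3-hydroxy-6,8a-dimethyl-1-oxo-3-(propan-2-yl)-1,2,3,3a,4,5,8,8a-octahydroazulen-4-yl 4-methoxybenzoate | COc1ccc(C(=O)O[C@H]2CC(C)=CC[C@@]3(C)C(=O)C[C@@](O)(C(C)C)[C@H]23)cc1 | target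

**Step count and risks**

Total steps: 10. Longest linear sequence: 10 steps (1 → 26).

Steps most likely to fail:

Step 9 (proposed new method). Three processes may defeat it. Acyl transfer may be slow, so that the lithium alkoxide undergoes retro-aldol cleavage of the side chain or takes the silyl group from the C4 oxygen. The enolate may be quenched by proton transfer from C7, followed by beta-elimination of the ester. The ylide may fail to close the seven-membered ring. The fallback uses known chemistry, sets out from 20 and comes back at 26. Silylation of the C6 hydroxyl (TBSCl, imidazole, DMF) should give the tert-butyldimethylsilyl ether F1. Takai–Lombardo methylenation (Zn, CH2Br2, TiCl4) of the methyl ketone should give the 1,1-disubstituted alkene F2. Cleavage of the enol ester with methyllithium (2.2 equiv) and alkylation of the lithium enolate with allyl bromide, anti to the C5 side chain, should give the C1-allyl ketone F3. Ring-closing metathesis (Grubbs second-generation catalyst, toluene, 60 °C) should close the cycloheptene with its trisubstituted alkene to give the bis-silyl ether F4. HF·pyridine should remove both silyl groups to give the diol F5. Acylation of the secondary C6 hydroxyl with 4-methoxybenzoyl chloride (pyridine, DMAP) should give 26.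

Step 5. The Grignard reagent may add 1,2 to the ketone in place of conjugate addition, or the vinyl group may be delivered to the face of the isopropyl group. The fallback sets out from 9 and comes back at 12. Silylation (TESOTf, 2,6-lutidine) should give the triethylsilyl ether of the enone F6. Copper-mediated conjugate addition (vinylmagnesium bromide, CuBr·SMe2, TESCl, THF, −78 °C) then relies on the steric bias against the isopropyl group in place of alkoxide delivery, and the enolate is trapped in the same flask as the triethylsilyl enol ether, which is 12.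

Step 7. Facial selectivity of the dipole at the vinyl group may be poor, which would erode the configuration at C6. The fallback puts C6 under reagent control; it sets out from 15 and comes back at 20. Oxidative cleavage of the vinyl group (OsO4 cat., NaIO4, 2,6-lutidine, dioxane/H2O) should give the aldehyde F7. Brown allylation with (−)-B-allyldiisopinocampheylborane (from (+)-alpha-pinene; non-oxidative work-up with ethanolamine) should give the (S)-homoallylic alcohol F8. Tsuji–Wacker oxidation (PdCl2 cat., CuCl, O2, DMF/H2O) of the terminal alkene should give the methyl ketone 20.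

**Further compounds**

F1 | step 9 | (3S,4R)-3-[(1S)-1-(tert-butyldimethylsilyloxy)-3-oxobutyl]-2-methyl-4-(propan-2-yl)-4-(triethylsilyloxy)cyclopent-1-en-1-yl 4-methoxybenzoate | CC1=C(OC(=O)c2ccc(OC)cc2)C[C@@](O[Si](CC)(CC)CC)(C(C)C)[C@@H]1[C@@H](O[Si](C)(C)C(C)(C)C)CC(C)=O
F2 | step 9 | (3S,4R)-3-[(1S)-1-(tert-butyldimethylsilyloxy)-3-methylbut-3-en-1-yl]-2-methyl-4-(propan-2-yl)-4-(triethylsilyloxy)cyclopent-1-en-1-yl 4-methoxybenzoate | CC1=C(OC(=O)c2ccc(OC)cc2)C[C@@](O[Si](CC)(CC)CC)(C(C)C)[C@@H]1[C@@H](O[Si](C)(C)C(C)(C)C)CC(C)=C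
F3 | step 9 | C1-allyl ketone: 2-allyl-2-methyl-3-[(1S)-1-(tert-butyldimethylsilyloxy)-3-methylbut-3-en-1-yl]-4-(propan-2-yl)-4-(triethylsilyloxy)cyclopentan-1-one, allyl trans to the side chain | C=CC[C@@]1(C)C(=O)C[C@@](O[Si](CC)(CC)CC)(C(C)C)[C@@H]1[C@@H](O[Si](C)(C)C(C)(C)C)CC(C)=C
F4 | step 9 | (3R,3aS,4S,8aR)-4-(tert-butyldimethylsilyloxy)-6,8a-dimethyl-3-(propan-2-yl)-3-(triethylsilyloxy)-2,3,3a,4,5,8-hexahydroazulen-1(8aH)-one | CC(C)(C)[Si](C)(C)O[C@H]1CC(C)=CC[C@@]2(C)C(=O)C[C@@](O[Si](CC)(CC)CC)(C(C)C)[C@H]12
F5 | step 9 | (3R,3aS,4S,8aR)-3,4-dihydroxy-6,8a-dimethyl-3-(propan-2-yl)-2,3,3a,4,5,8-hexahydroazulen-1(8aH)-one | O[C@H]1CC(C)=CC[C@@]2(C)C(=O)C[C@@](O)(C(C)C)[C@H]12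
F6 | step 5 | (4R)-2-methyl-4-(propan-2-yl)-4-(triethylsilyloxy)cyclopent-2-en-1-one | O=C1C[C@@](O[Si](CC)(CC)CC)(C(C)C)C=C1C
F7 | step 7 | (3R,4R)-3-formyl-2-methyl-4-(propan-2-yl)-4-(triethylsilyloxy)cyclopent-1-en-1-yl 4-methoxybenzoate | CC1=C(OC(=O)c2ccc(OC)cc2)C[C@@](O[Si](CC)(CC)CC)(C(C)C)[C@@H]1C=O
F8 | step 7 | (3S,4R)-3-[(1S)-1-hydroxybut-3-en-1-yl]-2-methyl-4-(propan-2-yl)-4-(triethylsilyloxy)cyclopent-1-en-1-yl 4-methoxybenzoate | CC1=C(OC(=O)c2ccc(OC)cc2)C[C@@](O[Si](CC)(CC)CC)(C(C)C)[C@@H]1[C@@H](O)CC=C
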